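## Analysis of the target

The target 22 is a monocyclic 2,3,6-trisubstituted piperidine. N1 is a free secondary amine, C2 bears a methyl group, C3 an acetoxy group, and C6 an unbranched 13-oxotetradecyl chain (twelve CH2 groups and a terminal methyl ketone). The SMILES decodes to (2R,3R,6S), which puts all three substituents on one face of the ring. In the chair the C2 methyl group and the C6 chain are equatorial and the C3 acetoxy group is axial.

Two relations tie the stereocentres together. One is a vicinal syn amino alcohol edge N1–C2–C3–O, with nitrogen on the methyl-bearing carbon. The other is a 1,4-cis relation between C3–O and C6–C1' across the C4–C5 bridge.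

There are three sensitive points:
- The ester sits β to a free secondary amine, so acetyl can shift from O to N once the amine is left unprotonated in base.
- The remote ketone must be masked whenever a carbon nucleophile or a hydride is used.
- The amine/ketone pair is at risk under reducing conditions.

The ring is easy to close. The hard part is the syn C2/C3 pair, which acyclic additions to α-amino aldehydes do not favour, and its registry with the remote C6, where the chain offers no functional handle.

The route exploits the edge N1–C2(CH3)–C3(O). This is the pattern left when a 1-azoniabicyclo[3.1.0]hexane is opened by an oxygen nucleophile at its bridgehead carbon. Read that way, N1, C3, C4, C5 and C6 are the five ring atoms of a pyrrolidine, and C2 with its methyl group is an exocyclic carbinol carbon. The C3/C6 cis relation of the piperidine is then the 2,5-cis relation of that pyrrolidine, the easiest relation to set in a five-membered azacycle.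

## Retrosynthetic reasoning

**From 22 to 20.** The last bonds cut are the N1–CH2Ph bond and the two C–O bonds of the ketal in 20, by way of the N-benzyl ketone 21. The amine is set free only in the final operation and only in an acidic medium. There it is protonated and cannot take the acetyl group from O3. The ketone appears after the last nucleophile and the last hydride have been used.

**From 20 to 19.** The O3–acyl bond is cut. N1 is still tertiary in 19, so the acetylation has no chemoselectivity problem.

**From 19 to 15 (key disconnection).** The bonds N1–C2 and C3–O of the piperidine are cut and N1 is reconnected to C3. The ring contracts to the cis-2,5-disubstituted pyrrolidine 15, in which the old C2 is a secondary carbinol carbon outside the ring.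

In the forward direction ester 16 ionises to the bicyclic aziridinium ion 17. The carboxylate opens 17 at the bridgehead to give ester 18, which is saponified to 19.

The cut is placed here and not at N1–C6 for three reasons:
- Nitrogen and oxygen change places, so the nitrogen-bearing carbon of 15 is the α-carbon of an amino acid. Because this carbon is inverted in the step, the cheap L series gives the right enantiomer.
- The remote C3/C6 relation becomes a 2,5-cis pyrrolidine relation.
- C2 and C3 are delivered together in one stereospecific event that also changes the ring size.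

The forward reaction has to achieve clean inversion at both carbons and opening of 17 at the bridgehead rather than at the methyl-bearing carbon.

**From 15 to 12.** The C–H bond of the carbinol carbon is cut (ketone 14), then the CO–CH3 bond (ester 12, through amide 13). The syn amino alcohol is the Felkin–Anh product of hydride addition to an α-(dialkylamino) ketone. The relation that is awkward in the piperidine is therefore the favoured one here.

**From 12 to 8.** The N–benzyl bond is cut (11), then the N–C5 and C5–H bonds of the pyrrolidine. Compound 11 should arise from keto carbamate 8 in a single hydrogenation, through amino ketone 9 and cyclic imine 10. The ester at C2 shields one face of 10, so the bought stereocentre sets C5.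

**From 8 to 6 and 4.** The bond between the ketone carbon and the chain is cut. The forward reaction is the ring-opening acylation of Grignard reagent 7 (from bromide 4) by the activated lactam 6. Lactam 6 comes from methyl L-pyroglutamate 5, the only source of chirality in the route. The whole C14 chain enters in one convergent step.

**From 4 to 1 and 2.** One CH2–CH2 bond of the chain is cut, three carbons from the ketal. Grignard reagent 3, made from chloride 1, is coupled once with the symmetrical dibromide 2. This gives the twelve methylenes and the masked methyl ketone in one step from bulk chemicals.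

## Alternatives that were turned down

**Alternative 1:** the textbook route, cutting N1–C6.
- *Forward key step.* Hydrogenolysis of carbamate A2 frees the amine, which condenses with the C6 ketone to cyclic imine A3. Hydrogenation of A3 then gives the 2,6-cis piperidine. A2 would be built by adding a carbon nucleophile to the α-amino aldehyde A1.
- *Why turned down.* The ring closure makes one C–N bond and one stereocentre, so the hard C2/C3 pair has to be set earlier, in an acyclic addition to A1. A1 is configurationally labile and belongs to the unnatural (R) series. Its Felkin–Anh preference leads to the anti amino alcohol, not the syn one needed, so chelation control or an inversion sequence must be added. The route is linear, protecting-group heavy, and puts its stereochemical risk in the least controllable step.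

**Alternative 2:** aza-Achmatowicz ring expansion, cutting the piperidine back to a furan.
- *Forward key step.* Oxidation of furfuryl sulfonamide A4 opens the furan to an enedione that nitrogen captures, giving the 6-hydroxy-dihydropyridin-3-one A5.
- *Why turned down.* The ring forms in one step but at the wrong oxidation level. The hemiaminal carbon C6, the C4=C5 alkene and the C3 ketone each need a separate reduction, two of them with a stereochemical outcome of their own. The reaction needs an electron-poor sulfonyl nitrogen, whose A(1,3) strain pushes the C2 and C6 substituents axial and complicates both reductions. The Lewis acid/silane reduction at C6 would also attack the ketal. Removing the sulfonyl group needs dissolving-metal conditions that neither the acetate nor the chain ketone tolerates. The steps after the key step outnumber those it saves.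

**Alternative 3:** hydrogenation of a flat pyridine, cutting all six C–H bonds of the ring.
- *Forward key step.* 2-Methylpyridin-3-ol A6 would be alkylated at C6 by cross-coupling and acetylated to pyridyl acetate A7. All-cis hydrogenation of A7 or its pyridinium salt would then set the three stereocentres at once.
- *Why turned down.* A7 holds no stereocentre to relay from, so the product is racemic unless a chiral catalyst tells apart the two faces of a pyridinium ion flanked by two similar alkyl groups. 3-Oxygenated pyridinium ions are reduced through enamine and enol tautomers that funnel into piperidin-3-one A8, where the C3 information is lost and C2 is epimerisable. Vinylic and allylic C–O hydrogenolysis competes as well. A resolution would discard half of a late intermediate.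

Key step: step 8

Assumption: compounds 1, 2 and 5 are taken as commercial, and the all-cis (2R,3R,6S) configuration decoded from the SMILES is the one that is made.

## Route

Step 1
Reactants: 1 2-(3-chloropropyl)-2-methyl-1,3-dioxolane; 2 1,9-dibromononane
Product: 4 2-(12-bromododecyl)-2-methyl-1,3-dioxolane, via Grignard reagent 3 (not isolated)
Conditions: 1, Mg, I2 (crystal), THF, reflux; then 2 (3 equiv), Li2CuCl4 (3 mol %), THF, −10 °C to rt
Reagents that add atoms: magnesium, [Mg] (stays only in intermediate 3)
Why: Copper-catalysed alkyl–alkyl cross-coupling of a primary Grignard reagent with a primary bromide (Kochi coupling); the excess of symmetrical 2 should hold the reaction at mono-coupling, and the surplus is removed by distillation. The ketal is inert to Grignard and cuprate species.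

Step 2
Reactants: 5 methyl (2S)-5-oxopyrrolidine-2-carboxylate (methyl L-pyroglutamate)
Product: 6 1-benzyl 2-methyl (2S)-5-oxopyrrolidine-1,2-dicarboxylate
Conditions: LiN(SiMe3)2 (1.0 equiv), THF, −78 °C; then CbzCl, −78 °C
Reagents that add atoms: benzyl chloroformate, O=C(Cl)OCc1ccccc1
Why: N-Acylation of the lactam anion; one equivalent of base removes the far more acidic N–H and leaves the C2–H alone, so the stereocentre should be kept. The carbamate turns the lactam carbonyl into an imide-type electrophile for step 3 and can be removed without acid, which spares the ketal.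

Step 3
Reactants: 4 2-(12-bromododecyl)-2-methyl-1,3-dioxolane; 6 1-benzyl 2-methyl (2S)-5-oxopyrrolidine-1,2-dicarboxylate
Product: 8 methyl (2S)-2-{[(benzyloxy)carbonyl]amino}-17-(2-methyl-1,3-dioxolan-2-yl)-5-oxoheptadecanoate, via Grignard reagent 7 (not isolated)
Conditions: 4, Mg, THF, 40 °C; then added to 6, THF, −40 °C; aqueous work-up
Reagents that add atoms: magnesium, [Mg] (stays only in intermediate 7)
Why: Ring-opening Grignard addition to an N-acyl lactam; the ring carbonyl is the most electrophilic of the three carbonyl groups. The tetrahedral adduct collapses to the acyclic carbamate anion, which discourages a second addition. C2 is not touched.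

Step 4
Reactants: 8 methyl (2S)-2-{[(benzyloxy)carbonyl]amino}-17-(2-methyl-1,3-dioxolan-2-yl)-5-oxoheptadecanoate
Product: 11 methyl (2S,5S)-5-[12-(2-methyl-1,3-dioxolan-2-yl)dodecyl]pyrrolidine-2-carboxylate (2,5-cis), via amino ketone 9 (not isolated), via cyclic imine 10 (not isolated)
Conditions: H2 (1 atm), Pd/C, MeOH, rt
Reagents that add atoms: none
Why: Hydrogenolysis of the Cbz group frees amine 9, which condenses with the C5 ketone to the five-membered imine 10 (intramolecular reductive amination). Heterogeneous hydrogenation of 10 should occur from the face opposite the C2 ester, which sets C5 as S, the 2,5-cis isomer. The neutral medium leaves the ketal intact.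

Step 5
Reactants: 11 methyl (2S,5S)-5-[12-(2-methyl-1,3-dioxolan-2-yl)dodecyl]pyrrolidine-2-carboxylate
Product: 12 methyl (2S,5S)-1-benzyl-5-[12-(2-methyl-1,3-dioxolan-2-yl)dodecyl]pyrrolidine-2-carboxylate
Conditions: BnBr, K2CO3, MeCN, 60 °C
Reagents that add atoms: benzyl bromide, BrCc1ccccc1
Why: SN2 N-alkylation of the secondary amine; the key step needs a nucleophilic tertiary nitrogen, and benzyl can be removed at the end by hydrogenolysis. The carbonate base is too weak to epimerise C2.

Step 6
Reactants: 12 methyl (2S,5S)-1-benzyl-5-[12-(2-methyl-1,3-dioxolan-2-yl)dodecyl]pyrrolidine-2-carboxylate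
Product: 14 1-{(2S,5S)-1-benzyl-5-[12-(2-methyl-1,3-dioxolan-2-yl)dodecyl]pyrrolidin-2-yl}ethan-1-one, via Weinreb amide 13 (not isolated)
Conditions: MeNH(OMe)·HCl, i-PrMgCl, THF, −15 °C; then MeMgCl, 0 °C, same flask; aqueous work-up
Reagents that add atoms: methylmagnesium chloride, C[Mg]Cl; N,O-dimethylhydroxylamine hydrochloride, CNOC.Cl (atoms stay only in intermediate 13)
Why: Aminolysis of the ester by the magnesium amide gives Weinreb amide 13, whose chelated adduct with MeMgCl lasts until work-up, so addition stops at the ketone (telescoped Weinreb ketone synthesis). The low temperature and the chelated intermediates should limit epimerisation at C2.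

Step 7
Reactants: 14 1-{(2S,5S)-1-benzyl-5-[12-(2-methyl-1,3-dioxolan-2-yl)dodecyl]pyrrolidin-2-yl}ethan-1-one
Product: 15 (1S)-1-{(2S,5S)-1-benzyl-5-[12-(2-methyl-1,3-dioxolan-2-yl)dodecyl]pyrrolidin-2-yl}ethan-1-ol
Conditions: LiBH(s-Bu)3, THF, −78 °C; aqueous NaOH work-up (no peroxide)
Reagents that add atoms: none
Why: Felkin–Anh-controlled hydride addition to an α-(dialkylamino) ketone. The C2–N bond stands perpendicular to the carbonyl plane and the bulky borohydride comes in anti to nitrogen, past the C2–H, which gives the (1S) alcohol, the syn amino alcohol. The peroxide-free work-up avoids N-oxidation.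

Step 8
Reactants: 15 (1S)-1-{(2S,5S)-1-benzyl-5-[12-(2-methyl-1,3-dioxolan-2-yl)dodecyl]pyrrolidin-2-yl}ethan-1-ol
Product: 19 (2R,3R,6S)-1-benzyl-2-methyl-6-[12-(2-methyl-1,3-dioxolan-2-yl)dodecyl]piperidin-3-ol, via pyrrolidine trifluoroacetate 16 (not isolated), via aziridinium trifluoroacetate 17 (not isolated), via piperidine trifluoroacetate 18 (not isolated)
Conditions: (CF3CO)2O, THF, 0 °C; Et3N, reflux (sealed tube, 100 °C, if slow); then 2.5 M aq NaOH, rt
Reagents that add atoms: trifluoroacetic anhydride, O=C(OC(=O)C(F)(F)F)C(F)(F)F (its carboxylate carries the oxygen to C3; the two carboxylate oxygens are equivalent, so O3 is either the former carbinol oxygen or one from the anhydride)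
Why: The alcohol is acylated to 16, and once Et3N frees the ring nitrogen its lone pair displaces the carboxylate from the side-chain carbon in a 3-exo-tet SN2 closure that gives the 1-azoniabicyclo[3.1.0]hexane 17. The carboxylate then attacks the bridgehead carbon (old pyrrolidine C2) anti to nitrogen and breaks the bond shared by the three- and five-membered rings, so the six-membered ring is not closed by a cyclisation but is the periphery of the bicycle set free by that cleavage, and NaOH finally removes the acyl group of 18. The closest known reaction type is the ring enlargement of N-alkyl prolinols to piperidin-3-ols through aziridinium ions with trifluoroacetic anhydride and triethylamine, which is known for secondary carbinols and for 5-substituted prolinols. The new C2 is set by inversion at the (S)-carbinol carbon (giving R), the new C3 by inversion at pyrrolidine C2 (S giving R), and C6 is the untouched pyrrolidine C5, so a syn amino alcohol on a 2,5-cis pyrrolidine maps onto the all-cis piperidine. The selectivity needed is regiochemical: the carboxylate must return to the bridgehead and not to the methyl-bearing carbon, and both are secondary. Reversibility secures it, since trifluoroacetate leaves again at reflux, so 16 keeps re-ionising while the equilibrium drains into 18, a strain-free chair with both α-substituents equatorial and only the ester axial. The substrate helps, because the benzyl group of the 2,5-cis pyrrolidine sits trans to both substituents and so places the lone pair on the face of the side chain, ready for backside attack. No carbocation is involved, so no stereochemical leakage is expected, and the ketal is inert to the buffered medium.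

Step 9
Reactants: 19 (2R,3R,6S)-1-benzyl-2-methyl-6-[12-(2-methyl-1,3-dioxolan-2-yl)dodecyl]piperidin-3-ol
Product: 20 (2R,3R,6S)-1-benzyl-2-methyl-6-[12-(2-methyl-1,3-dioxolan-2-yl)dodecyl]piperidin-3-yl acetate
Conditions: Ac2O, pyridine, DMAP (cat.), CH2Cl2, rt
Reagents that add atoms: acetic anhydride, CC(=O)OC(C)=O
Why: DMAP-catalysed esterification of the axial secondary alcohol; N1 is tertiary and cannot be acylated, and no stereocentre is touched.

Step 10
Reactants: 20 (2R,3R,6S)-1-benzyl-2-methyl-6-[12-(2-methyl-1,3-dioxolan-2-yl)dodecyl]piperidin-3-yl acetate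
Product: 22 (2R,3R,6S)-2-methyl-6-(13-oxotetradecyl)piperidin-3-yl acetate, (−)-3-O-acetylspectaline, via N-benzyl ketone 21 (not isolated)
Conditions: AcOH–H2O 4:1, 50 °C; then Pd(OH)2/C, H2 (1 atm), rt, same flask; short cold aq NaHCO3 work-up
Reagents that add atoms: water, O
Why: Aqueous acetic acid hydrolyses the dioxolane to ketone 21 without touching the acetate. Hydrogenolysis of the benzylic C–N bond in the same acidic medium frees N1 as its ammonium salt, which cannot attack the ester. An isolated dialkyl ketone is inert to these hydrogenation conditions, and the brief cold bicarbonate wash liberates the base.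

## Compound list

1 | 2-(3-chloropropyl)-2-methyl-1,3-dioxolane | CC1(OCCO1)CCCCl | starting material
2 | 1,9-dibromononane | BrCCCCCCCCCBr | starting material
3 | [3-(2-methyl-1,3-dioxolan-2-yl)propyl]magnesium chloride | CC1(OCCO1)CCC[Mg]Cl | intermediate
4 | 2-(12-bromododecyl)-2-methyl-1,3-dioxolane | CC1(OCCO1)CCCCCCCCCCCCBr | intermediate
5 | methyl (2S)-5-oxopyrrolidine-2-carboxylate | COC(=O)[C@@H]1CCC(=O)N1 | starting material
6 | 1-benzyl 2-methyl (2S)-5-oxopyrrolidine-1,2-dicarboxylate | COC(=O)[C@@H]1CCC(=O)N1C(=O)OCc2ccccc2 | intermediate
7 | [12-(2-methyl-1,3-dioxolan-2-yl)dodecyl]magnesium bromide | CC1(OCCO1)CCCCCCCCCCCC[Mg]Br | intermediate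
8 | methyl (2S)-2-{[(benzyloxy)carbonyl]amino}-17-(2-methyl-1,3-dioxolan-2-yl)-5-oxoheptadecanoate | CC1(OCCO1)CCCCCCCCCCCCC(=O)CC[C@H](NC(=O)OCc2ccccc2)C(=O)OC | intermediate
9 | methyl (2S)-2-amino-17-(2-methyl-1,3-dioxolan-2-yl)-5-oxoheptadecanoate | CC1(OCCO1)CCCCCCCCCCCCC(=O)CC[C@H](N)C(=O)OC | intermediate
10 | methyl (2S)-5-[12-(2-methyl-1,3-dioxolan-2-yl)dodecyl]-3,4-dihydro-2H-pyrrole-2-carboxylate | CC1(OCCO1)CCCCCCCCCCCCC2=N[C@@H](CC2)C(=O)OC | intermediate
11 | methyl (2S,5S)-5-[12-(2-methyl-1,3-dioxolan-2-yl)dodecyl]pyrrolidine-2-carboxylate | CC1(OCCO1)CCCCCCCCCCCC[C@H]2CC[C@H](N2)C(=O)OC | intermediate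
12 | methyl (2S,5S)-1-benzyl-5-[12-(2-methyl-1,3-dioxolan-2-yl)dodecyl]pyrrolidine-2-carboxylate | CC1(OCCO1)CCCCCCCCCCCC[C@H]2CC[C@H](N2Cc3ccccc3)C(=O)OC | intermediate
13 | (2S,5S)-1-benzyl-N-methoxy-N-methyl-5-[12-(2-methyl-1,3-dioxolan-2-yl)dodecyl]pyrrolidine-2-carboxamide | CC1(OCCO1)CCCCCCCCCCCC[C@H]2CC[C@H](N2Cc3ccccc3)C(=O)N(C)OC | intermediate
14 | 1-{(2S,5S)-1-benzyl-5-[12-(2-methyl-1,3-dioxolan-2-yl)dodecyl]pyrrolidin-2-yl}ethan-1-one | CC1(OCCO1)CCCCCCCCCCCC[C@H]2CC[C@H](N2Cc3ccccc3)C(C)=O | intermediate
15 | (1S)-1-{(2S,5S)-1-benzyl-5-[12-(2-methyl-1,3-dioxolan-2-yl)dodecyl]pyrrolidin-2-yl}ethan-1-ol | CC1(OCCO1)CCCCCCCCCCCC[C@H]2CC[C@H](N2Cc3ccccc3)[C@H](C)O | intermediate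
16 | (1S)-1-{(2S,5S)-1-benzyl-5-[12-(2-methyl-1,3-dioxolan-2-yl)dodecyl]pyrrolidin-2-yl}ethyl trifluoroacetate | CC1(OCCO1)CCCCCCCCCCCC[C@H]2CC[C@H](N2Cc3ccccc3)[C@H](C)OC(=O)C(F)(F)F | intermediate
17 | (2S,5S,6R)-1-benzyl-6-methyl-2-[12-(2-methyl-1,3-dioxolan-2-yl)dodecyl]-1-azoniabicyclo[3.1.0]hexane trifluoroacetate (methyl endo) | CC1(OCCO1)CCCCCCCCCCCC[C@H]2CC[C@H]3[C@@H](C)[N@@+]23Cc4ccccc4.[O-]C(=O)C(F)(F)F | intermediate
18 | (2R,3R,6S)-1-benzyl-2-methyl-6-[12-(2-methyl-1,3-dioxolan-2-yl)dodecyl]piperidin-3-yl trifluoroacetate | CC1(OCCO1)CCCCCCCCCCCC[C@H]2CC[C@@H](OC(=O)C(F)(F)F)[C@@H](C)N2Cc3ccccc3 | intermediate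
19 | (2R,3R,6S)-1-benzyl-2-methyl-6-[12-(2-methyl-1,3-dioxolan-2-yl)dodecyl]piperidin-3-ol | CC1(OCCO1)CCCCCCCCCCCC[C@H]2CC[C@@H](O)[C@@H](C)N2Cc3ccccc3 | intermediate
20 | (2R,3R,6S)-1-benzyl-2-methyl-6-[12-(2-methyl-1,3-dioxolan-2-yl)dodecyl]piperidin-3-yl acetate | CC1(OCCO1)CCCCCCCCCCCC[C@H]2CC[C@@H](OC(C)=O)[C@@H](C)N2Cc3ccccc3 | intermediate
21 | (2R,3R,6S)-1-benzyl-2-methyl-6-(13-oxotetradecyl)piperidin-3-yl acetate | CC(=O)CCCCCCCCCCCC[C@H]1CC[C@@H](OC(C)=O)[C@@H](C)N1Cc2ccccc2 | intermediate
22 | (2R,3R,6S)-2-methyl-6-(13-oxotetradecyl)piperidin-3-yl acetate, (−)-3-O-acetylspectaline | CC(=O)CCCCCCCCCCCC[C@H]1CC[C@@H](OC(C)=O)[C@@H](C)N1 | target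

## Step count and risk

Total step count: 10. Longest linear sequence: 9 steps (steps 2 to 10 from 5, or steps 1 and 3 to 10 from 1).

**Step 8 (key step).**
- *Risk.* Ionisation may be slow, because the methyl group must take the endo position of the bicyclic aziridinium ion, on the same face as the C6 chain. Equilibration may also be incomplete, with the carboxylate returning to the methyl-bearing carbon, and elimination may set in on long heating.
- *Fallback.* It sets out from bromide 4 and comes back at target 22; it gives up the ring enlargement for a catalytic setting of C2/C3 followed by reductive ring closure. Grignard reagent 7 is acylated with N-methoxy-N-methylpent-4-enamide to the alkenyl ketone F1. Ozonolysis with Me2S work-up gives the keto aldehyde F2. A syn-selective catalytic asymmetric Henry reaction with nitroethane (Cu(OAc)2, chiral diamine ligand, amine base) gives the nitro alcohol F3. Hydrogenation over Raney Ni reduces the nitro group; the amine condenses with the C6 ketone and the cyclic imine is reduced from the less hindered face to the all-cis piperidinol F4. O-Selective acetylation of the ammonium salt (AcCl in CF3CO2H), followed by water to cleave the ketal, leads to 22.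

**Step 7.**
- *Risk.* Facial selectivity may be poor if lithium chelation between the ring nitrogen and the carbonyl oxygen competes with the Felkin–Anh conformer. The α-amino ketone may also epimerise before it is reduced.
- *Fallback.* It sets out from ester 12 and comes back at 15; the stereocentre is set by forming the C–C bond instead of the C–H bond, so chelation works for the desired isomer. Reduction with i-Bu2AlH in toluene at −78 °C gives the aldehyde F5. MeMgBr in Et2O then adds to the magnesium chelate of nitrogen and oxygen from the side of the C2–H, which leads to the same (1S) syn amino alcohol 15 and bypasses ketone 14.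

**Step 3.**
- *Risk.* The Grignard reagent may attack the carbamate carbonyl (loss of the Cbz group) or the methyl ester, or add a second time to the new ketone.
- *Fallback.* It sets out from bromide 4 and comes back at 8; the hard nucleophile is replaced by a catalytic acylation. Zinc dust with LiCl in THF converts 4 into the alkylzinc bromide F6. Commercial N-Cbz-L-glutamic acid 1-methyl ester is condensed with ethanethiol (carbodiimide, DMAP) to the S-ethyl thioester F7. A Fukuyama coupling of F6 and F7 with PdCl2(PPh3)2 gives 8 without touching the ester or the carbamate, and step 2 is no longer needed.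

**Step 10.**
- *Risk.* Hydrogenolysis of a benzyl group flanked by two α-branched carbons may be sluggish. The acetyl group may also move from O3 to N1 while the amine is free during the basic work-up.
- *Fallback.* It sets out from 20 and comes back at 22; hydrogenolysis is replaced by a chloroformate dealkylation. 2,2,2-Trichloroethyl chloroformate in MeCN at reflux (K2CO3) cleaves the benzyl group as its chloride and gives the trichloroethyl carbamate F8. Zn dust in AcOH–H2O at 50 °C removes the carbamate and hydrolyses the ketal in one acidic operation, and 22 is isolated as in step 10 or kept as its salt.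

## Further compounds

F1 | step 8 | 17-(2-methyl-1,3-dioxolan-2-yl)heptadec-1-en-5-one | CC1(OCCO1)CCCCCCCCCCCCC(=O)CCC=C
F2 | step 8 | 16-(2-methyl-1,3-dioxolan-2-yl)-4-oxohexadecanal | CC1(OCCO1)CCCCCCCCCCCCC(=O)CCC=O
F3 | step 8 | (2R,3R)-3-hydroxy-18-(2-methyl-1,3-dioxolan-2-yl)-2-nitrooctadecan-6-one | CC1(OCCO1)CCCCCCCCCCCCC(=O)CC[C@@H](O)[C@@H](C)[N+](=O)[O-]
F4 | step 8 | (2R,3R,6S)-2-methyl-6-[12-(2-methyl-1,3-dioxolan-2-yl)dodecyl]piperidin-3-ol | CC1(OCCO1)CCCCCCCCCCCC[C@H]2CC[C@@H](O)[C@@H](C)N2
F5 | step 7 | (2S,5S)-1-benzyl-5-[12-(2-methyl-1,3-dioxolan-2-yl)dodecyl]pyrrolidine-2-carbaldehyde | CC1(OCCO1)CCCCCCCCCCCC[C@H]2CC[C@H](N2Cc3ccccc3)C=O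
F6 | step 3 | [12-(2-methyl-1,3-dioxolan-2-yl)dodecyl]zinc bromide | CC1(OCCO1)CCCCCCCCCCCC[Zn]Br
F7 | step 3 | methyl (2S)-2-{[(benzyloxy)carbonyl]amino}-5-(ethylsulfanyl)-5-oxopentanoate | CCSC(=O)CC[C@H](NC(=O)OCc1ccccc1)C(=O)OC
F8 | step 10 | 2,2,2-trichloroethyl (2R,3R,6S)-3-acetoxy-2-methyl-6-[12-(2-methyl-1,3-dioxolan-2-yl)dodecyl]piperidine-1-carboxylate | CC1(OCCO1)CCCCCCCCCCCC[C@H]2CC[C@@H](OC(C)=O)[C@@H](C)N2C(=O)OCC(Cl)(Cl)Cl
A1 | alternative 1 | benzyl N-[(2R)-1-oxopropan-2-yl]carbamate | C[C@@H](NC(=O)OCc1ccccc1)C=O
A2 | alternative 1 | benzyl N-[(2R,3R)-3-hydroxy-18-(2-methyl-1,3-dioxolan-2-yl)-6-oxooctadecan-2-yl]carbamate | CC1(OCCO1)CCCCCCCCCCCCC(=O)CC[C@@H](O)[C@@H](C)NC(=O)OCc2ccccc2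
A3 | alternative 1 | (2R,3R)-2-methyl-6-[12-(2-methyl-1,3-dioxolan-2-yl)dodecyl]-2,3,4,5-tetrahydropyridin-3-ol | CC1(OCCO1)CCCCCCCCCCCCC2=N[C@H](C)[C@H](O)CC2
A4 | alternative 2 | 4-methyl-N-[(1R)-1-{5-[12-(2-methyl-1,3-dioxolan-2-yl)dodecyl]furan-2-yl}ethyl]benzenesulfonamide | CC1(OCCO1)CCCCCCCCCCCCc2ccc(o2)[C@@H](C)NS(=O)(=O)c3ccc(C)cc3
A5 | alternative 2 | (2R)-6-hydroxy-2-methyl-6-[12-(2-methyl-1,3-dioxolan-2-yl)dodecyl]-1-(4-methylbenzenesulfonyl)-1,6-dihydropyridin-3(2H)-one | CC1(OCCO1)CCCCCCCCCCCCC2(O)C=CC(=O)[C@@H](C)N2S(=O)(=O)c3ccc(C)cc3
A6 | alternative 3 | 2-methylpyridin-3-ol | Cc1ncccc1O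
A7 | alternative 3 | 2-methyl-6-(13-oxotetradecyl)pyridin-3-yl acetate | CC(=O)CCCCCCCCCCCCc1ccc(OC(C)=O)c(C)n1
A8 | alternative 3 | 2-methyl-6-(13-oxotetradecyl)piperidin-3-one | CC(=O)CCCCCCCCCCCCC1CCC(=O)C(C)N1
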